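**Retrosynthetic overview**

- The strategy rests on ring A of the target: chroman C6 carries the acyl group, both neighbours (C5, C7) carry OH, and the pyran oxygen O1 (on C8a) is para to the acyl carbon. The two flanking hydroxyls are equivalent towards the ketone. Either one can therefore be tied to the benzylic carbon next to ring B as a flavanone C ring, which leaves only the para oxygen free to build the pyran.
- Target 17 is disconnected at the O1–C2 bond of that sacrificial C ring plus two linker C–H bonds, leading back to the 7,8-fused and 6,7-fused 3'-prenyl dimethylchromanoflavanones 14 and 15, which open to the same dihydrochalcone.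
- The ring-B prenyl group comes from an aromatic Claisen rearrangement of the 4'-O-(1,1-dimethylallyl) ethers 12/13, made by O-alkylation with chloroalkyne 2 and semihydrogenation.
- The dimethylpyran comes from the propargyl-ether Claisen cascade of 7-O-ether 3 (naringenin 1 + 2), followed by hydrogenation of the chromene.
- Ring order: rings A, B and the sacrificial C ring arrive together in naringenin; the pyran is closed on ring A through O7 and saturated; the prenyl group is put on ring B; the C ring is cut last.

Key step: step 12

Remark on the chemistry: the target has no stereocentre, so no enantiomer has to be chosen. Naringenin is used as the racemate and its C2 centre disappears in step 12. Flavanone numbering (O1, C2, C3, C4, C4a, C5–C8, C8a, primed B ring) is used for all tetracycles. The twin steps 2/3, 4/5, 6/7, 8/9 and 10/11 are each one flask operation on the unseparated regioisomeric pair; they are written separately so that each equation has one product.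

**Route**

Step 1
Reactants: 1 naringenin (racemic); 2 3-chloro-3-methylbut-1-yne
Product: 3 7-O-(2-methylbut-3-yn-2-yl)naringenin (racemic)
Conditions: 2 (1.3 equiv), K2CO3 (1.1 equiv), KI (cat.), CuI (cat.), acetone, 55 °C, Ar
Reagents that add atoms: 3-chloro-3-methylbut-1-yne (compound 2), C#CC(C)(C)Cl
Why: The 7-OH is para to the C4 carbonyl and not hydrogen-bonded, so it is the most acidic phenol and the only one ionised by about one equivalent of carbonate, and the copper-assisted etherification of the tertiary propargylic chloride should therefore give the 7-aryl ether while the chelated 5-OH and the less acidic 4'-OH stay free.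

Step 2
Reactants: 3 7-O-(2-methylbut-3-yn-2-yl)naringenin
Product: 5 angular (7,8-fused) 2,2-dimethylchromenoflavanone, via 8-allenylnaringenin 4 (not isolated)
Conditions: PhNEt2, 185 °C, Ar; cold dilute HCl wash to remove the amine
Reagents that add atoms: none
Why: This is the aryl propargyl ether Claisen cascade, in which a [3,3] shift to C8 and enolisation give allenylphenol 4, whose 1,5-H shift to an o-quinone methide and oxa-6π electrocyclisation close the 2H-pyran with O7 kept as the ring oxygen.

Step 3
Reactants: 3 7-O-(2-methylbut-3-yn-2-yl)naringenin
Product: 7 linear (6,7-fused) 2,2-dimethylchromenoflavanone, via 6-allenylnaringenin 6 (not isolated)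
Conditions: same flask as step 2 (PhNEt2, 185 °C, Ar)
Reagents that add atoms: none
Why: The same propargyl Claisen cascade runs through the other ortho carbon (C6), again with O7 as the pyran oxygen, and this isomer need not be separated from 5 because both lead to the same final product.

Step 4
Reactants: 5 angular 2,2-dimethylchromenoflavanone
Product: 8 angular (7,8-fused) 2,2-dimethylchromanoflavanone
Conditions: H2 (1 atm), 10% Pd/C, EtOAc, rt, stopped after one equivalent of H2
Reagents that add atoms: none
Why: Neutral heterogeneous hydrogenation of the cis-disubstituted styrene-type chromene alkene is fast, the chelated aryl ketone and the benzylic C2–O1 bond should survive at 1 atm, and no prenyl group is present yet to compete.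

Step 5
Reactants: 7 linear 2,2-dimethylchromenoflavanone
Product: 9 linear (6,7-fused) 2,2-dimethylchromanoflavanone
Conditions: same flask as step 4 (H2, Pd/C, EtOAc, rt)
Reagents that add atoms: none
Why: The same catalytic hydrogenation of the chromene C=C applies to the linear isomer.

Step 6
Reactants: 8 angular 2,2-dimethylchromanoflavanone; 2 3-chloro-3-methylbut-1-yne
Product: 10 angular 4'-O-(2-methylbut-3-yn-2-yl) ether
Conditions: 2 (1.5 equiv), K2CO3 (1.2 equiv), KI (cat.), CuI (cat.), acetone, 55 °C, Ar
Reagents that add atoms: 3-chloro-3-methylbut-1-yne (compound 2), C#CC(C)(C)Cl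
Why: The 4'-OH is the only phenol that can be alkylated, since 5-OH is held in the hydrogen bond to C4=O and all other oxygens are ring ethers, so the same copper-assisted propargylic etherification should give the tertiary aryl ether; any reversible C-ring opening and reclosure would only interconvert the two regioisomers.

Step 7
Reactants: 9 linear 2,2-dimethylchromanoflavanone; 2 3-chloro-3-methylbut-1-yne
Product: 11 linear 4'-O-(2-methylbut-3-yn-2-yl) ether
Conditions: same flask as step 6 (2, K2CO3, KI cat., CuI cat., acetone, 55 °C)
Reagents that add atoms: 3-chloro-3-methylbut-1-yne (compound 2), C#CC(C)(C)Cl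
Why: The same selective phenol etherification at the only free, non-chelated OH applies.

Step 8
Reactants: 10 angular 4'-O-(2-methylbut-3-yn-2-yl) ether
Product: 12 angular 4'-O-(2-methylbut-3-en-2-yl) ether
Conditions: H2 (1 atm), Lindlar catalyst, quinoline, EtOAc, rt
Reagents that add atoms: none
Why: Lindlar semihydrogenation stops at the terminal alkene and should give the 1,1-dimethylallyl aryl ether without touching the flavanone ketone or the C2–O1 bond.

Step 9
Reactants: 11 linear 4'-O-(2-methylbut-3-yn-2-yl) ether
Product: 13 linear 4'-O-(2-methylbut-3-en-2-yl) ether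
Conditions: same flask as step 8 (H2, Lindlar catalyst, quinoline, EtOAc, rt)
Reagents that add atoms: none
Why: The same alkyne semihydrogenation applies.

Step 10
Reactants: 12 angular 4'-O-(2-methylbut-3-en-2-yl) ether
Product: 14 angular 3'-prenyl-2,2-dimethylchromanoflavanone
Conditions: degassed m-xylene, 130 °C, Ar; neutral work-up (evaporation, chromatography)
Reagents that add atoms: none
Why: In this aromatic Claisen rearrangement the [3,3] shift delivers the CH2 terminus to either of the two equivalent carbons ortho to the 4'-oxygen (para is blocked by C2), which inverts the allyl unit to the prenyl group before tautomerisation restores the phenol, and the neutral hydrocarbon medium avoids acid-induced chroman formation.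

Step 11
Reactants: 13 linear 4'-O-(2-methylbut-3-en-2-yl) ether
Product: 15 linear 3'-prenyl-2,2-dimethylchromanoflavanone
Conditions: same flask as step 10 (m-xylene, 130 °C, Ar)
Reagents that add atoms: none
Why: The same aromatic Claisen rearrangement to the ortho position of ring B applies.

Step 12
Reactants: 14 angular 3'-prenyl-2,2-dimethylchromanoflavanone; 15 linear 3'-prenyl-2,2-dimethylchromanoflavanone
Product: 17 target dihydrochalcone CNP0080516.0, via chalcone phenolate 16 (not isolated)
Conditions: NaOH (4 equiv, 1 M aq)/EtOH, Ar, rt; then Na2S2O4 (4 equiv), 65 °C; work-up with pH 6–7 phosphate buffer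
Reagents that add atoms: none
Why: Hydroxide removes a C3 proton and the ring-A phenoxide is expelled from C2 (E1cB retro-oxa-Michael, assisted by the para-phenoxide of ring B), so that both 14 and 15 give the single 2',6'-dihydroxychalcone 16, in which the two ortho oxygens are equivalent and the pyran oxygen lies para to the acyl group. Dithionite then reduces only the polarised enone C=C (sulfoxylate conjugate addition and loss of SO2, or electron transfer, then protonation), forming the two linker C–H bonds. The closest known reactions are the alkaline flavanone–chalcone opening run together with reduction to a dihydrochalcone, and the dithionite conjugate reduction of chalcones. No ring is closed, since the pyranone C ring is opened at O1–C2, and no stereocentre is created, the racemic C2 centre and the alkene geometry both being erased. The step needs 1,4-reduction in preference to the prenyl alkene and the ketone: the isolated trisubstituted alkene has no acceptor character, and the carbonyl is deactivated by its ortho-phenoxide/chelate. Because hydroxide is consumed as dithionite is oxidised, the pH should drift to about 10, where the less charged chalcone stays in rapid equilibrium with any reclosed flavanone and is drained irreversibly to 17, and no acid strong enough to cyclise the ortho-prenylphenol is used.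

**Compound list**

1 | naringenin, racemic (5,7,4'-trihydroxyflavanone) | O=C1CC(c2ccc(O)cc2)Oc2cc(O)cc(O)c21 | starting material
2 | 3-chloro-3-methylbut-1-yne | C#CC(C)(C)Cl | starting material
3 | 7-O-(2-methylbut-3-yn-2-yl)naringenin, racemic | C#CC(C)(C)Oc1cc(O)c2c(c1)OC(c1ccc(O)cc1)CC2=O | intermediate
4 | 8-(3-methylbuta-1,2-dienyl)naringenin (8-allenylnaringenin), racemic, not isolated | CC(C)=C=Cc1c(O)cc(O)c2c1OC(c1ccc(O)cc1)CC2=O | intermediate
5 | angular 2,2-dimethylchromenoflavanone (2H-pyran fused at C7–C8 through O7; 5-OH, 4'-OH free), racemic | O=C1CC(c2ccc(O)cc2)Oc2c1c(O)cc1OC(C)(C)C=Cc12 | intermediate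
6 | 6-(3-methylbuta-1,2-dienyl)naringenin (6-allenylnaringenin), racemic, not isolated | CC(C)=C=Cc1c(O)cc2OC(c3ccc(O)cc3)CC(=O)c2c1O | intermediate
7 | linear 2,2-dimethylchromenoflavanone (2H-pyran fused at C6–C7 through O7), racemic | O=C1CC(c2ccc(O)cc2)Oc2cc3OC(C)(C)C=Cc3c(O)c21 | intermediate
8 | angular 2,2-dimethylchromanoflavanone (saturated pyran at C7–C8), racemic | O=C1CC(c2ccc(O)cc2)Oc2c1c(O)cc1OC(C)(C)CCc12 | intermediate
9 | linear 2,2-dimethylchromanoflavanone (saturated pyran at C6–C7), racemic | O=C1CC(c2ccc(O)cc2)Oc2cc3OC(C)(C)CCc3c(O)c21 | intermediate
10 | angular 4'-O-(2-methylbut-3-yn-2-yl) ether of 8, racemic | O=C1CC(c2ccc(OC(C)(C)C#C)cc2)Oc2c1c(O)cc1OC(C)(C)CCc12 | intermediate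
11 | linear 4'-O-(2-methylbut-3-yn-2-yl) ether of 9, racemic | O=C1CC(c2ccc(OC(C)(C)C#C)cc2)Oc2cc3OC(C)(C)CCc3c(O)c21 | intermediate
12 | angular 4'-O-(2-methylbut-3-en-2-yl) ether, racemic | O=C1CC(c2ccc(OC(C)(C)C=C)cc2)Oc2c1c(O)cc1OC(C)(C)CCc12 | intermediate
13 | linear 4'-O-(2-methylbut-3-en-2-yl) ether, racemic | O=C1CC(c2ccc(OC(C)(C)C=C)cc2)Oc2cc3OC(C)(C)CCc3c(O)c21 | intermediate
14 | angular 3'-prenyl-2,2-dimethylchromanoflavanone (4'-OH, 5-OH free), racemic | O=C1CC(c2ccc(O)c(CC=C(C)C)c2)Oc2c1c(O)cc1OC(C)(C)CCc12 | intermediate
15 | linear 3'-prenyl-2,2-dimethylchromanoflavanone, racemic | O=C1CC(c2ccc(O)c(CC=C(C)C)c2)Oc2cc3OC(C)(C)CCc3c(O)c21 | intermediate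
16 | (E)-1-(5,7-dihydroxy-2,2-dimethylchroman-6-yl)-3-(4-hydroxy-3-prenylphenyl)prop-2-en-1-one, formed as its phenolate, not isolated | CC(C)=CCc1cc(/C=C/C(=O)c2c(O)cc3c(c2O)CCC(C)(C)O3)ccc1O | intermediate
17 | 1-(5,7-dihydroxy-2,2-dimethylchroman-6-yl)-3-(4-hydroxy-3-prenylphenyl)propan-1-one (CNP0080516.0), achiral | CC(C)=CCc1cc(CCC(=O)c2c(O)cc3c(c2O)CCC(C)(C)O3)ccc1O | target

**Step count**

Total step count: 12 written steps, corresponding to 7 flask operations because the twin steps are run on the regioisomeric pair together.
Longest linear sequence: 7 steps (1, 2, 4, 6, 8, 10, 12).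

**Steps most likely to fail**

1. Step 12. The conjugate reduction of the electron-rich polyphenolate enone may stall, the opened chalcone may reclose or be oxidised by air before it is reduced, or the ketone may be over-reduced. Fallback: starting from 14 and 15, the C ring would be opened with concurrent O-acetylation (Ac2O, NaOAc, 120 °C, the known behaviour of 5-hydroxyflavanones) to give the chalcone triacetate F1, which cannot reclose and is a better Michael acceptor. Its enone would be reduced in the 1,4-sense with Stryker's reagent ([(Ph3P)CuH]6, toluene, rt), which leaves the prenyl alkene and the aryl acetates alone, to give the dihydrochalcone triacetate F2. Mild methanolysis (K2CO3, MeOH, rt) would then rejoin the route at 17.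

2. Step 1. The ether may form at the 4'-OH or twice, and base may open the C ring and expose further phenoxides. Fallback: starting from 1, the pyran would be built directly by condensation with 3-methylbut-2-enal (ethylenediammonium diacetate cat., xylene, 120 °C, or pyridine at the same temperature). C-alkylation of the resorcinol-type ring A at C8 or C6, dehydration to the o-quinone methide and oxa-6π closure through the non-chelated O7 should give the chromenes directly, rejoining the route at 5 and 7 and bypassing 3. Ring B has no meta oxygen and should not react.

3. Step 10 (and its twin, step 11). The tertiary allyl ether may fragment with loss of isoprene in place of rearranging, or the new ortho-prenylphenol may cyclise onto its alkene at the Claisen temperature. Fallback: starting from 8 and 9, the 4'-OH would be allylated (allyl bromide, K2CO3, acetone) to the allyl ethers F3 (angular) and F4 (linear). The robust allyl aryl ether Claisen rearrangement (PhNEt2, 190 °C) should give the 3'-allylphenols F5 and F6. Olefin cross-metathesis with 2-methylbut-2-ene (Grubbs second-generation catalyst, CH2Cl2, 40 °C) would convert allyl into prenyl, rejoining the route at 14 and 15 and replacing steps 6 to 11.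

**Further compounds**

F1 | step 12 | (E)-chalcone triacetate (2',6',4-tri-O-acetyl derivative of 16) | CC(C)=CCc1cc(/C=C/C(=O)c2c(OC(C)=O)cc3c(c2OC(C)=O)CCC(C)(C)O3)ccc1OC(C)=O
F2 | step 12 | dihydrochalcone triacetate (tri-O-acetyl derivative of 17) | CC(C)=CCc1cc(CCC(=O)c2c(OC(C)=O)cc3c(c2OC(C)=O)CCC(C)(C)O3)ccc1OC(C)=O
F0 | step 1 | none | none
F3 | step 10 | angular 4'-O-allyl ether of 8, racemic | O=C1CC(c2ccc(OCC=C)cc2)Oc2c1c(O)cc1OC(C)(C)CCc12
F4 | step 10 | linear 4'-O-allyl ether of 9, racemic | O=C1CC(c2ccc(OCC=C)cc2)Oc2cc3OC(C)(C)CCc3c(O)c21
F5 | step 10 | angular 3'-allyl-2,2-dimethylchromanoflavanone, racemic | O=C1CC(c2ccc(O)c(CC=C)c2)Oc2c1c(O)cc1OC(C)(C)CCc12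
F6 | step 10 | linear 3'-allyl-2,2-dimethylchromanoflavanone, racemic | O=C1CC(c2ccc(O)c(CC=C)c2)Oc2cc3OC(C)(C)CCc3c(O)c21
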